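The azulene is grown, not imported. Its seven-membered ring (C3a', C4'–C8', C8a') is read as the six carbons of a 2-methyl-5-isopropylphenyl ring plus one inserted carbon, C8a'. C4'-CH3 and C7'-isopropyl are the para substituents of that benzene, and C3', already bonded to indenone C2, is its benzylic carbon. The chain C3'–CH2–C(=O)–CHN2 ends in the diazo carbon that becomes C8a'. One rhodium-catalysed operation closes the five-membered ring (C8a'–C3a') and expands the arene (C8a'–C8'), leaving a ketone at C1' for the last methyl group. The precursor is a 2,3-disubstituted indenone bearing a CH(aryl)CH2C(=O)CHN2 arm at C2 and a dioxolane-masked aldehyde at C4.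

Key step: step 11

Remark: primed locants refer to the azulene, unprimed ones to the indenone; the target is achiral, and the sp3 centres made on the way (C3', C8a') are racemic or mixed and vanish on aromatisation. The annulation partner must carry bromine between the free and the masked formyl group, with the methyl group next to the free one, so it is built from 3-iodo-4-methylbenzaldehyde; this aldehyde and 2-bromo-4-isopropyl-1-methylbenzene are assumed purchasable.

Step 1
Reactants: 1 2-bromo-4-isopropyl-1-methylbenzene
Product: 3 5-isopropyl-2-methylbenzaldehyde, via aryllithium 2 (not isolated)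
Conditions: n-BuLi, THF, −78 °C; then DMF, −78 °C → rt; 1 M HCl
Reagents that add atoms: N,N-dimethylformamide, CN(C)C=O
Why: Bromine–lithium exchange followed by formylation of the aryllithium with DMF (Bouveault-type aldehyde synthesis) places the formyl group ortho to methyl and meta to isopropyl with no regiochemical ambiguity.

Step 2
Reactants: 3 5-isopropyl-2-methylbenzaldehyde; 4 Meldrum's acid
Product: 5 5-(5-isopropyl-2-methylbenzylidene)-2,2-dimethyl-1,3-dioxane-4,6-dione
Conditions: piperidine (cat.), AcOH (cat.), toluene, rt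
Reagents that add atoms: none
Why: Knoevenagel condensation of a non-enolisable aryl aldehyde with the highly acidic Meldrum's acid is fast under amine/acid catalysis and is driven by loss of water.

Step 3
Reactants: 5 5-(5-isopropyl-2-methylbenzylidene)-2,2-dimethyl-1,3-dioxane-4,6-dione; 6 1-propynylmagnesium bromide
Product: 7 5-[1-(5-isopropyl-2-methylphenyl)but-2-yn-1-yl]-2,2-dimethyl-1,3-dioxane-4,6-dione (racemic)
Conditions: THF, 0 °C → rt; 1 M HCl
Reagents that add atoms: none
Why: Arylidene Meldrum's acids are exceptionally strong Michael acceptors, so the alkynyl Grignard reagent undergoes conjugate addition without copper; the new benzylic centre (later C3') forms racemic, which is harmless because it is erased on aromatisation.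

Step 4
Reactants: 7 5-[1-(5-isopropyl-2-methylphenyl)but-2-yn-1-yl]-2,2-dimethyl-1,3-dioxane-4,6-dione
Product: 8 methyl 3-(5-isopropyl-2-methylphenyl)hex-4-ynoate (racemic)
Conditions: MeOH, pyridine, 90 °C (sealed vessel)
Reagents that add atoms: methanol, CO
Why: Alcoholysis of the Meldrum's ring releases acetone and a malonic half-ester that decarboxylates on heating in pyridine (alcoholysis–decarboxylation), leaving the alkyne and the benzylic centre untouched.

Step 5
Reactants: 9 3-iodo-4-methylbenzaldehyde
Product: 10 2-(3-iodo-4-methylphenyl)-1,3-dioxolane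
Conditions: ethylene glycol, TsOH·H2O (cat.), toluene, reflux, Dean–Stark trap
Reagents that add atoms: ethylene glycol, OCCO
Why: Acid-catalysed acetalisation with azeotropic removal of water masks the future C4 aldehyde against the basic, organometallic and carbenoid steps that follow.

Step 6
Reactants: 10 2-(3-iodo-4-methylphenyl)-1,3-dioxolane
Product: 12 2-(2-bromo-3-iodo-4-methylphenyl)-1,3-dioxolane, via aryllithium 11 (not isolated)
Conditions: lithium 2,2,6,6-tetramethylpiperidide, THF, −78 °C; then BrCCl2CCl2Br, −78 °C → rt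
Reagents that add atoms: 1,2-dibromo-1,1,2,2-tetrachloroethane, BrC(Cl)(Cl)C(Cl)(Cl)Br
Why: Directed ortho-metalation by a hindered, non-nucleophilic lithium amide removes the one ring proton flanked by both iodine and the acetal (the most acidic site and the most stable aryllithium, so halogen migration has no driving force), and the aryllithium is then brominated by the positive-bromine donor.

Step 7
Reactants: 12 2-(2-bromo-3-iodo-4-methylphenyl)-1,3-dioxolane
Product: 14 2-bromo-3-(1,3-dioxolan-2-yl)-6-methylbenzaldehyde, via aryl Grignard reagent 13 (not isolated)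
Conditions: i-PrMgCl·LiCl, THF, −40 °C; then DMF, −40 → 0 °C; aq. NH4Cl
Reagents that add atoms: N,N-dimethylformamide, CN(C)C=O
Why: Iodine–magnesium exchange is far faster than bromine–magnesium exchange, so only the C–I bond is metalated, and the ortho-bromoaryl Grignard reagent, stable at low temperature, is formylated by DMF.

Step 8
Reactants: 14 2-bromo-3-(1,3-dioxolan-2-yl)-6-methylbenzaldehyde; 8 methyl 3-(5-isopropyl-2-methylphenyl)hex-4-ynoate
Product: 15 methyl 3-[4-(1,3-dioxolan-2-yl)-3,7-dimethyl-1-oxo-1H-inden-2-yl]-3-(5-isopropyl-2-methylphenyl)propanoate (racemic)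
Conditions: Pd(OAc)2 (5 mol%), Na2CO3, n-Bu4NCl, DMA, 100 °C
Reagents that add atoms: none
Why: Larock indenone annulation, in which zerovalent palladium inserts into C–Br, the aryl group adds to the less hindered methyl-bearing alkyne carbon, and the vinylpalladium closes onto the neighbouring free aldehyde before β-hydride elimination gives the ketone, so that CH3 ends at C3 and the branched chain at C2 while the masked aldehyde cannot compete.

Step 9
Reactants: 15 methyl 3-[4-(1,3-dioxolan-2-yl)-3,7-dimethyl-1-oxo-1H-inden-2-yl]-3-(5-isopropyl-2-methylphenyl)propanoate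
Product: 16 3-[4-(1,3-dioxolan-2-yl)-3,7-dimethyl-1-oxo-1H-inden-2-yl]-3-(5-isopropyl-2-methylphenyl)propanoic acid (racemic)
Conditions: LiOH, THF/MeOH/H2O, rt; then 1 M HCl to pH 4, 0 °C
Reagents that add atoms: lithium hydroxide, [Li+].[OH-]
Why: Saponification of an unhindered methyl ester, tolerated because the indenone has no α-hydrogen and the dioxolane is base-stable and survives a brief, cold, mildly acidic work-up.

Step 10
Reactants: 16 3-[4-(1,3-dioxolan-2-yl)-3,7-dimethyl-1-oxo-1H-inden-2-yl]-3-(5-isopropyl-2-methylphenyl)propanoic acid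
Product: 18 2-[4-diazo-1-(5-isopropyl-2-methylphenyl)-3-oxobutyl]-4-(1,3-dioxolan-2-yl)-3,7-dimethyl-1H-inden-1-one (racemic), via mixed anhydride 17 (not isolated)
Conditions: ClCO2Et, Et3N, THF, −15 °C; then CH2N2 (excess, Et2O), 0 °C → rt
Reagents that add atoms: diazomethane, C=[N+]=[N-]
Why: Acylation of diazomethane by a mixed carbonic anhydride (first stage of an Arndt–Eistert sequence) gives the terminal α-diazo ketone under neutral conditions, and the tetrasubstituted indenone alkene is too hindered for dipolar cycloaddition with diazomethane.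

Step 11
Reactants: 18 2-[4-diazo-1-(5-isopropyl-2-methylphenyl)-3-oxobutyl]-4-(1,3-dioxolan-2-yl)-3,7-dimethyl-1H-inden-1-one
Product: 20 4-(1,3-dioxolan-2-yl)-2-(7-isopropyl-4-methyl-1-oxo-1,2,3,8a-tetrahydroazulen-3-yl)-3,7-dimethyl-1H-inden-1-one (mixture of diastereomers), via norcaradiene 19 (not isolated)
Conditions: Rh2(OAc)4 (1 mol%), CH2Cl2, reflux, slow addition of 18 at high dilution; filtration through neutral Al2O3, no silica, no acid
Reagents that add atoms: none
Why: Dirhodium tetraacetate expels N2 from the diazo ketone to give an electrophilic rhodium carbenoid, which cyclopropanates the ipso–ortho(H) bond of the electron-rich cymene ring (bonds C8a'–C3a' and C8a'–C8') to a norcaradiene that opens by thermally allowed disrotatory 6π electrocyclic cleavage of the C3a'–C8' bond to the cycloheptatriene. The closest known reaction type is the intramolecular Buchner reaction of 1-diazo-4-arylbutan-2-ones, which gives 3,8a-dihydroazulen-1(2H)-ones. The five-membered ring (C1', C2', C3', C3a', C8a') closes by carbenoid addition through the tether in the 5-exo mode onto the ipso carbon, whereas the seven-membered ring is not cyclised but arises by one-carbon expansion of the arene. The new sp3 centre C8a' forms as a mixture relative to C3' with no controlling element, which does not matter because both centres become sp2 in step 12. The step needs site selectivity between the two ipso–ortho bonds, secured by the ortho methyl group that makes the alternative bond tetrasubstituted, and chemoselectivity against the indenone, secured by its electron-poor tetrasubstituted C2=C3 bond and by the unfavourable seven-membered size of any carbonyl ylide. Acid is excluded during isolation because it would open the norcaradiene to a 2-tetralone.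

Step 12
Reactants: 20 4-(1,3-dioxolan-2-yl)-2-(7-isopropyl-4-methyl-1-oxo-1,2,3,8a-tetrahydroazulen-3-yl)-3,7-dimethyl-1H-inden-1-one
Product: 23 3-[4-(1,3-dioxolan-2-yl)-3,7-dimethyl-1-oxo-1H-inden-2-yl]-7-isopropyl-4-methylazulen-1-yl trifluoromethanesulfonate, via potassium enolate 21 (not isolated), via dihydroazulenyl triflate 22 (not isolated)
Conditions: KN(SiMe3)2 (1.05 equiv), THF, −78 °C; PhNTf2, −78 → 0 °C; then chloranil, 0 °C → rt; aq. NH4Cl
Reagents that add atoms: N-phenylbis(trifluoromethanesulfonimide), O=S(=O)(N(c1ccccc1)S(=O)(=O)C(F)(F)F)C(F)(F)F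
Why: The C8a' hydrogen, α to the ketone and conjugated with the triene, is far more acidic than the vinylogous C3 methyl of the indenone (which has no α-hydrogen), so the cross-conjugated enolate forms and is O-sulfonylated (enol triflate formation), after which chloranil dehydrogenates the labile dihydroazulene in the same flask by hydride abstraction to an azulenium ion and proton loss, erasing both sp3 centres before the oxidisable C1' methyl group is present.

Step 13
Reactants: 23 3-[4-(1,3-dioxolan-2-yl)-3,7-dimethyl-1-oxo-1H-inden-2-yl]-7-isopropyl-4-methylazulen-1-yl trifluoromethanesulfonate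
Product: 24 4-(1,3-dioxolan-2-yl)-2-(7-isopropyl-1,4-dimethylazulen-3-yl)-3,7-dimethyl-1H-inden-1-one
Conditions: Pd(OAc)2 (5 mol%), SPhos (10 mol%), trimethylboroxine, K3PO4, dioxane/H2O, 90 °C
Reagents that add atoms: trimethylboroxine, CB1OB(C)OB(C)O1
Why: Suzuki–Miyaura methylation of a stable aryl triflate, with an electron-rich biarylphosphine to promote oxidative addition at the electron-rich azulenyl C–O bond, leaves ketone, acetal and azulene untouched.

Step 14
Reactants: 24 4-(1,3-dioxolan-2-yl)-2-(7-isopropyl-1,4-dimethylazulen-3-yl)-3,7-dimethyl-1H-inden-1-one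
Product: 25 2-(7-isopropyl-1,4-dimethylazulen-3-yl)-3,7-dimethyl-1-oxo-1H-indene-4-carbaldehyde
Conditions: 1 M HCl, THF, rt
Reagents that add atoms: water, O
Why: Acid-catalysed acetal hydrolysis unmasks only the C4 aldehyde, because the azulene positions that react with protons or aldehydes (C1', C3') are both substituted.

Compound list
1 | 2-bromo-4-isopropyl-1-methylbenzene | Cc1ccc(C(C)C)cc1Br | starting material
2 | (5-isopropyl-2-methylphenyl)lithium | [Li]c1cc(C(C)C)ccc1C | intermediate
3 | 5-isopropyl-2-methylbenzaldehyde | Cc1ccc(C(C)C)cc1C=O | intermediate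
4 | Meldrum's acid (2,2-dimethyl-1,3-dioxane-4,6-dione) | CC1(C)OC(=O)CC(=O)O1 | starting material
5 | 5-(5-isopropyl-2-methylbenzylidene)-2,2-dimethyl-1,3-dioxane-4,6-dione | Cc1ccc(C(C)C)cc1C=C1C(=O)OC(C)(C)OC1=O | intermediate
6 | 1-propynylmagnesium bromide | CC#C[Mg]Br | starting material
7 | 5-[1-(5-isopropyl-2-methylphenyl)but-2-yn-1-yl]-2,2-dimethyl-1,3-dioxane-4,6-dione (racemic) | CC#CC(c1cc(C(C)C)ccc1C)C1C(=O)OC(C)(C)OC1=O | intermediate
8 | methyl 3-(5-isopropyl-2-methylphenyl)hex-4-ynoate (racemic) | CC#CC(CC(=O)OC)c1cc(C(C)C)ccc1C | intermediate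
9 | 3-iodo-4-methylbenzaldehyde | Cc1ccc(C=O)cc1I | starting material
10 | 2-(3-iodo-4-methylphenyl)-1,3-dioxolane | Cc1ccc(C2OCCO2)cc1I | intermediate
11 | [6-(1,3-dioxolan-2-yl)-2-iodo-3-methylphenyl]lithium | Cc1ccc(C2OCCO2)c([Li])c1I | intermediate
12 | 2-(2-bromo-3-iodo-4-methylphenyl)-1,3-dioxolane | Cc1ccc(C2OCCO2)c(Br)c1I | intermediate
13 | [2-bromo-3-(1,3-dioxolan-2-yl)-6-methylphenyl]magnesium chloride | Cc1ccc(C2OCCO2)c(Br)c1[Mg]Cl | intermediate
14 | 2-bromo-3-(1,3-dioxolan-2-yl)-6-methylbenzaldehyde | Cc1ccc(C2OCCO2)c(Br)c1C=O | intermediate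
15 | methyl 3-[4-(1,3-dioxolan-2-yl)-3,7-dimethyl-1-oxo-1H-inden-2-yl]-3-(5-isopropyl-2-methylphenyl)propanoate (racemic) | CC1=C(C(CC(=O)OC)c2cc(C(C)C)ccc2C)C(=O)c2c(C)ccc(C3OCCO3)c21 | intermediate
16 | 3-[4-(1,3-dioxolan-2-yl)-3,7-dimethyl-1-oxo-1H-inden-2-yl]-3-(5-isopropyl-2-methylphenyl)propanoic acid (racemic) | CC1=C(C(CC(=O)O)c2cc(C(C)C)ccc2C)C(=O)c2c(C)ccc(C3OCCO3)c21 | intermediate
17 | ethyl carbonic anhydride of acid 16 (racemic) | CC1=C(C(CC(=O)OC(=O)OCC)c2cc(C(C)C)ccc2C)C(=O)c2c(C)ccc(C3OCCO3)c21 | intermediate
18 | 2-[4-diazo-1-(5-isopropyl-2-methylphenyl)-3-oxobutyl]-4-(1,3-dioxolan-2-yl)-3,7-dimethyl-1H-inden-1-one (racemic) | CC1=C(C(CC(=O)C=[N+]=[N-])c2cc(C(C)C)ccc2C)C(=O)c2c(C)ccc(C3OCCO3)c21 | intermediate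
19 | norcaradiene valence isomer of 20: cyclopropane C8a'–C3a'–C8' fused to the cyclopentanone and to a cyclohexa-1,3-diene (mixture of diastereomers) | CC1=C(C2CC(=O)C3C4C(C(C)C)=CC=C(C)C234)C(=O)c2c(C)ccc(C5OCCO5)c21 | intermediate
20 | 4-(1,3-dioxolan-2-yl)-2-(7-isopropyl-4-methyl-1-oxo-1,2,3,8a-tetrahydroazulen-3-yl)-3,7-dimethyl-1H-inden-1-one (mixture of diastereomers) | CC1=C(C2CC(=O)C3C=C(C(C)C)C=CC(C)=C23)C(=O)c2c(C)ccc(C3OCCO3)c21 | intermediate
21 | potassium 3-[4-(1,3-dioxolan-2-yl)-3,7-dimethyl-1-oxo-1H-inden-2-yl]-7-isopropyl-4-methyl-2,3-dihydroazulen-1-olate (racemic) | CC1=C(C2CC([O-])=C3C=C(C(C)C)C=CC(C)=C23)C(=O)c2c(C)ccc(C4OCCO4)c21.[K+] | intermediate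
22 | 3-[4-(1,3-dioxolan-2-yl)-3,7-dimethyl-1-oxo-1H-inden-2-yl]-7-isopropyl-4-methyl-2,3-dihydroazulen-1-yl trifluoromethanesulfonate (racemic) | CC1=C(C2CC(OS(=O)(=O)C(F)(F)F)=C3C=C(C(C)C)C=CC(C)=C23)C(=O)c2c(C)ccc(C4OCCO4)c21 | intermediate
23 | 3-[4-(1,3-dioxolan-2-yl)-3,7-dimethyl-1-oxo-1H-inden-2-yl]-7-isopropyl-4-methylazulen-1-yl trifluoromethanesulfonate | CC1=C(c2cc(OS(=O)(=O)C(F)(F)F)c3cc(C(C)C)ccc(C)c2-3)C(=O)c2c(C)ccc(C4OCCO4)c21 | intermediate
24 | 4-(1,3-dioxolan-2-yl)-2-(7-isopropyl-1,4-dimethylazulen-3-yl)-3,7-dimethyl-1H-inden-1-one | CC1=C(c2cc(C)c3cc(C(C)C)ccc(C)c2-3)C(=O)c2c(C)ccc(C4OCCO4)c21 | intermediate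
25 | 2-(7-isopropyl-1,4-dimethylazulen-3-yl)-3,7-dimethyl-1-oxo-1H-indene-4-carbaldehyde | CC1=C(c2cc(C)c3cc(C(C)C)ccc(C)c2-3)C(=O)c2c(C)ccc(C=O)c21 | target

Total steps: 14. Longest linear sequence: 11 steps (steps 1–4 and 8–14); the branch of steps 5–7 joins at step 8.

Steps most likely to fail

Step 11. The carbenoid may be diverted before it reaches the cymene ring (addition to the indenone C2=C3 bond, ylide formation at the indenone oxygen, carbene dimerisation), or traces of acid during isolation may trigger the norcaradiene-to-tetralone rearrangement. The fallback gives up the ring expansion and takes the azulene ready-made from commercial guaiazulene. Vilsmeier formylation (POCl3, DMF) at its free nucleophilic ring position should give 5-isopropyl-3,8-dimethylazulene-1-carbaldehyde F1. Seyferth–Gilbert homologation with the Ohira–Bestmann reagent (K2CO3, MeOH) should give 1-ethynyl-5-isopropyl-3,8-dimethylazulene F2. Deprotonation with LiN(SiMe3)2 and quenching with MeI should give 5-isopropyl-3,8-dimethyl-1-(prop-1-yn-1-yl)azulene F3. Larock annulation of this alkyne with bromo aldehyde 14 under the conditions of step 8, the aryl group again going to the methyl-bearing alkyne carbon, should lead directly to 24. The fallback sets out from 14 and returns at 24, bypassing steps 8 to 13.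

Step 8. Oxidative addition into the doubly ortho-substituted C–Br bond may be too slow, so that palladium precipitates before turnover, or the alkyne may insert with the opposite orientation. The fallback replaces the redox-neutral annulation by a reductive carbocyclisation followed by a separate oxidation. Compounds 14 and 8 with NiBr2(dppe) and zinc dust in MeCN at 80 °C should give methyl 3-[4-(1,3-dioxolan-2-yl)-1-hydroxy-3,7-dimethyl-1H-inden-2-yl]-3-(5-isopropyl-2-methylphenyl)propanoate F4 (mixture of diastereomers); zerovalent nickel inserts more readily into hindered aryl bromides, and the alkoxide formed is not prone to β-hydride elimination. Oxidation of this doubly activated alcohol with MnO2 in CH2Cl2 should then give 15. The fallback sets out from 14 and 8 and returns at 15.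

Step 12. The base may act at the wrong site (vinylogous deprotonation of the indenone C3 methyl group), or the heptafulvene-type triflate may oligomerise before it is oxidised. The fallback installs the methyl group by nucleophilic addition instead of enol triflate chemistry. MeCeCl2 (from MeLi and CeCl3, THF, −78 °C) is weakly basic and should add to the easily enolised but more electrophilic cyclopentanone carbonyl of 20, not to the hindered conjugated indenone ketone, giving 4-(1,3-dioxolan-2-yl)-2-(1-hydroxy-7-isopropyl-1,4-dimethyl-1,2,3,8a-tetrahydroazulen-3-yl)-3,7-dimethyl-1H-inden-1-one F5 (mixture of diastereomers). Dehydration with Burgess reagent should give 4-(1,3-dioxolan-2-yl)-2-(7-isopropyl-1,4-dimethyl-2,3-dihydroazulen-3-yl)-3,7-dimethyl-1H-inden-1-one F6 (racemic), and chloranil in toluene should dehydrogenate it to 24. The fallback sets out from 20 and returns at 24, bypassing steps 12 and 13.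

Further compounds
F1 | step 11 | 5-isopropyl-3,8-dimethylazulene-1-carbaldehyde | O=Cc1cc(C)c2cc(C(C)C)ccc(C)c12
F2 | step 11 | 1-ethynyl-5-isopropyl-3,8-dimethylazulene | C#Cc1cc(C)c2cc(C(C)C)ccc(C)c12
F3 | step 11 | 5-isopropyl-3,8-dimethyl-1-(prop-1-yn-1-yl)azulene | CC#Cc1cc(C)c2cc(C(C)C)ccc(C)c12
F4 | step 8 | methyl 3-[4-(1,3-dioxolan-2-yl)-1-hydroxy-3,7-dimethyl-1H-inden-2-yl]-3-(5-isopropyl-2-methylphenyl)propanoate (mixture of diastereomers) | CC1=C(C(CC(=O)OC)c2cc(C(C)C)ccc2C)C(O)c2c(C)ccc(C3OCCO3)c21
F5 | step 12 | 4-(1,3-dioxolan-2-yl)-2-(1-hydroxy-7-isopropyl-1,4-dimethyl-1,2,3,8a-tetrahydroazulen-3-yl)-3,7-dimethyl-1H-inden-1-one (mixture of diastereomers) | CC1=C(C2CC(C)(O)C3C=C(C(C)C)C=CC(C)=C23)C(=O)c2c(C)ccc(C4OCCO4)c21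
F6 | step 12 | 4-(1,3-dioxolan-2-yl)-2-(7-isopropyl-1,4-dimethyl-2,3-dihydroazulen-3-yl)-3,7-dimethyl-1H-inden-1-one (racemic) | CC1=C(C2CC(C)=C3C=C(C(C)C)C=CC(C)=C23)C(=O)c2c(C)ccc(C4OCCO4)c21
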